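**Retrosynthetic overview**
- The target comes from a 7,8-diol by Yamaguchi acylation of the secondary C8–OH and final desilylation. The diol comes from OH-directed reduction of a 7-acyl-7-hydroxycycloheptan-8-one.
- That cycloheptanone comes from a 1-(1,2-dioxoalkyl)cyclohexanol by an α-ketol 1,2-shift (six→seven). The diketone comes from a cis-fused keto lactone plus (E)-1-diazopent-3-en-2-one.
- The keto lactone is closed by SN2 of an acrylic acid onto a trans-diaxial α-bromoketone. Its carbon frame comes from Mukaiyama–Michael addition of an acetate ketene acetal to a cyclohexenone, followed by α-methylenation.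
- The cyclohexenone comes from 2-methylcyclohex-2-enone by asymmetric β-borylation/oxidation, silylation and dehydrogenation.
- Ring order: purchased six-membered carbocycle, then γ-lactone, then expansion of the six-membered ring to the seven-membered ring.

Assumption: names use benzofuran and cyclohepta[b]furan numbering; TBDPS = tert-butyldiphenylsilyl, TBS = tert-butyldimethylsilyl; LDA, LiHMDS and DMDO are used as ready-made solutions.

**Step 1**
Reactants: 1 2-methylcyclohex-2-en-1-one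
Product: 3 (2S,3R)-3-hydroxy-2-methylcyclohexan-1-one, via pinacol boronate 2 (not isolated)
Conditions: B2pin2, CuCl (3 mol %), NaOtBu (5 mol %), Josiphos-type ligand (the enantiomer giving 3R), MeOH, THF, rt; then 30% H2O2, pH 7 buffer, 0 °C
Reagents that add atoms: hydrogen peroxide OO; bis(pinacolato)diboron CC1(C)OB(OC1(C)C)B1OC(C)(C)C(C)(C)O1 (boron stays only in 2)
Why: In this copper-catalysed enantioselective conjugate borylation the ligand selects the enone face and sets C3, C–B oxidation proceeds with retention, and the epimerisable C2 methyl settles trans (diequatorial).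

**Step 2**
Reactants: 3 (2S,3R)-3-hydroxy-2-methylcyclohexan-1-one
Product: 4 (2S,3R)-3-(tert-butyldiphenylsilyloxy)-2-methylcyclohexan-1-one
Conditions: TBDPSCl, imidazole, DMF, rt
Reagents that add atoms: tert-butyl(chloro)diphenylsilane CC(C)(C)[Si](Cl)(c1ccccc1)c1ccccc1
Why: This is an imidazole-promoted silyl ether formation that touches no stereocentre, and TBDPS is chosen because it survives the TFA of step 7.

**Step 3**
Reactants: 4 (2S,3R)-3-(tert-butyldiphenylsilyloxy)-2-methylcyclohexan-1-one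
Product: 5 (5R,6S)-5-(tert-butyldiphenylsilyloxy)-6-methylcyclohex-2-en-1-one
Conditions: LDA, THF, −78 °C; then PhS(Cl)=NtBu, −78 °C
Reagents that add atoms: none
Why: Kinetic deprotonation at the unsubstituted α-CH2 followed by Mukaiyama sulfinimidoyl chloride dehydrogenation gives the enone at −78 °C without enolising toward the β-silyloxy side, so neither stereocentre is disturbed.

**Step 4**
Reactants: 6 tert-butyl acetate
Product: 7 1-tert-butoxy-1-(tert-butyldimethylsilyloxy)ethene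
Conditions: LDA, THF, −78 °C; TBSCl, DMPU, −78 °C→rt
Reagents that add atoms: tert-butyl(chloro)dimethylsilane CC(C)(C)[Si](C)(C)Cl
Why: O-Silylation of the lithium ester enolate gives the ketene silyl acetal, and no stereocentre is involved.

**Step 5**
Reactants: 5 (5R,6S)-5-(tert-butyldiphenylsilyloxy)-6-methylcyclohex-2-en-1-one; 7 1-tert-butoxy-1-(tert-butyldimethylsilyloxy)ethene
Product: 8 tert-butyl 2-[(1S,4S,5R)-3-(tert-butyldimethylsilyloxy)-5-(tert-butyldiphenylsilyloxy)-4-methylcyclohex-2-en-1-yl]acetate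
Conditions: Tf2NH (2 mol %), CH2Cl2, −78 °C
Reagents that add atoms: none
Why: In this Mukaiyama–Michael addition, axial attack trans to the pseudo-equatorial 5-silyloxy group sets the future C3a, and silyl transfer keeps the ketone as a regiodefined TBS enol ether.

**Step 6**
Reactants: 8 tert-butyl 2-[(1S,4S,5R)-3-(tert-butyldimethylsilyloxy)-5-(tert-butyldiphenylsilyloxy)-4-methylcyclohex-2-en-1-yl]acetate
Product: 11 tert-butyl 2-[(1R,4S,5R)-3-(tert-butyldimethylsilyloxy)-5-(tert-butyldiphenylsilyloxy)-4-methylcyclohex-2-en-1-yl]prop-2-enoate, via Mannich base 9 (not isolated), via methiodide 10 (not isolated)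
Conditions: LDA, THF, −78 °C; CH2=NMe2+ I− (1.05 equiv), −78→0 °C; MeI, Et2O, rt; DBU, CH2Cl2, rt
Reagents that add atoms: Eschenmoser's salt C=[N+](C)C.[I-]; iodomethane CI (methyl stays only in 10)
Why: An ester-enolate Mannich reaction followed by Hofmann-type elimination achieves α-methylenation, and because the ketone is masked as its enol ether only the ester is deprotonated and the ring stereocentres stay fixed.

**Step 7**
Reactants: 11 tert-butyl 2-[(1R,4S,5R)-3-(tert-butyldimethylsilyloxy)-5-(tert-butyldiphenylsilyloxy)-4-methylcyclohex-2-en-1-yl]prop-2-enoate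
Product: 14 (3aS,5R,6S,7aR)-5-(tert-butyldiphenylsilyloxy)-6-methyl-3-methylidenehexahydro-1-benzofuran-2,7-dione, via bromoketone 12 (not isolated), via bromo acid 13 (not isolated)
Conditions: NBS, CH2Cl2, −78→0 °C; TFA (20 vol %), rt, evaporate; NaHCO3, DMF, rt
Reagents that add atoms: N-bromosuccinimide O=C1CCC(=O)N1Br (bromine stays only in 12 and 13)
Why: Bromination of the silyl enol ether occurs axially and anti to the axial acrylate arm, and after acidolysis of the tert-butyl ester the carboxylate displaces the trans-diaxial bromide by intramolecular SN2 with inversion, which sets C7a and forces the cis ring fusion.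

**Step 8**
Reactants: 15 (E)-pent-3-en-2-one
Product: 17 (E)-1-diazopent-3-en-2-one, via trifluoroacetyl diketone 16 (not isolated)
Conditions: LiHMDS, THF, −78 °C; CF3CO2CH2CF3; 5% HCl wash; MsN3, Et3N, H2O (1 equiv), MeCN, rt
Reagents that add atoms: methanesulfonyl azide CS(=O)(=O)N=[N+]=[N-]; 2,2,2-trifluoroethyl trifluoroacetate O=C(OCC(F)(F)F)C(F)(F)F (acyl group stays only in 16)
Why: Detrifluoroacetylative diazo transfer (Claisen activation then Regitz-type transfer) gives the α,β-unsaturated diazoketone without the pyrazoline formation seen with acid chloride/diazomethane, and the E alkene is untouched.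

**Step 9**
Reactants: 14 (3aS,5R,6S,7aR)-5-(tert-butyldiphenylsilyloxy)-6-methyl-3-methylidenehexahydro-1-benzofuran-2,7-dione; 17 (E)-1-diazopent-3-en-2-one
Product: 18 (3aS,5R,6S,7R,7aR)-5-(tert-butyldiphenylsilyloxy)-7-[(3E)-1-diazo-2-oxopent-3-en-1-yl]-7-hydroxy-6-methyl-3-methylidenehexahydro-1-benzofuran-2(3H)-one
Conditions: 17, LDA, THF, −78 °C; then 14, −78 °C; AcOH quench at −78 °C
Reagents that add atoms: none
Why: This is an aldol-type 1,2-addition of the lithiated α-diazoketone to the activated α-acyloxy ketone, in which equatorial attack on the convex face (opposite the axial C3a–C3 bond and anti to the C6 methyl and C7a oxygen) sets C7 with the hydroxyl on the lactone-oxygen face.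

**Step 10**
Reactants: 18 (3aS,5R,6S,7R,7aR)-5-(tert-butyldiphenylsilyloxy)-7-[(3E)-1-diazo-2-oxopent-3-en-1-yl]-7-hydroxy-6-methyl-3-methylidenehexahydro-1-benzofuran-2(3H)-one
Product: 20 (3aS,5R,6S,7R,8aR)-7-[(E)-but-2-enoyl]-5-(tert-butyldiphenylsilyloxy)-7-hydroxy-6-methyl-3-methylidenehexahydro-2H-cyclohepta[b]furan-2,8(3H)-dione, via hydroxy diketone 19 (not isolated)
Conditions: DMDO (1.05 equiv, dried acetone solution), CH2Cl2, −40→0 °C, evaporate; Cu(OTf)2 (10 mol %), 4 Å MS, CH2Cl2, rt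
Reagents that add atoms: dimethyldioxirane CC1(C)OO1
Why: Proposed new method: a telescoped diazo-to-ketone oxygen transfer and Cu(II)-templated α-ketol (acyloin) 1,2-shift used as a six-to-seven ring expansion, in which DMDO attacks the nucleophilic diazo carbon (N2 loss, far faster than epoxidation of the two electron-poor alkenes) to give vicinal diketone 19, Cu(II) then holds the C7 hydroxyl and the adjacent carbonyl syn-periplanar so that the electron-rich C6–C7 σ bond (not the acyloxy-deactivated C7a–C7 bond) migrates suprafacially and with retention at C6 onto one face of that carbonyl, which transfers the carbinol configuration of 19 to the new carbinol carbon (OH cis to the C6 methyl, crotonoyl on the opposite face), while the estimated gain from 1,2- to 1,3-diketone (about 7 kcal/mol) outweighs the estimated extra cycloheptanone strain (about 3–4 kcal/mol); the closest known reaction types are the Lewis-acid-catalysed α-ketol rearrangement of β-hydroxy-α-dicarbonyl compounds, steroid D-homoannulation and dioxirane oxidation of α-diazoketones, none shown as a one-flask six-to-seven expansion of an enone-bearing diketone with carbinol-to-carbinol chirality transfer.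

**Step 11**
Reactants: 20 (3aS,5R,6S,7R,8aR)-7-[(E)-but-2-enoyl]-5-(tert-butyldiphenylsilyloxy)-7-hydroxy-6-methyl-3-methylidenehexahydro-2H-cyclohepta[b]furan-2,8(3H)-dione
Product: 21 (3aS,5R,6S,7S,8S,8aR)-7-[(E)-but-2-enoyl]-5-(tert-butyldiphenylsilyloxy)-7,8-dihydroxy-6-methyl-3-methylideneoctahydro-2H-cyclohepta[b]furan-2-one
Conditions: Me4NBH(OAc)3, MeCN/AcOH, −30 °C
Reagents that add atoms: none
Why: In this Saksena–Evans-type hydroxyl-directed reduction, boron binds the C7–OH and delivers hydride to the same face of the more electrophilic ring ketone, which sets C8 as the trans-diol, while triacetoxyborohydride leaves the conjugated enone and the α-methylene lactone alone.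

**Step 12**
Reactants: 21 (3aS,5R,6S,7S,8S,8aR)-7-[(E)-but-2-enoyl]-5-(tert-butyldiphenylsilyloxy)-7,8-dihydroxy-6-methyl-3-methylideneoctahydro-2H-cyclohepta[b]furan-2-one; 22 (S)-2-methylbutanoic acid
Product: 24 (3aS,5R,6S,7S,8S,8aR)-7-[(E)-but-2-enoyl]-5-(tert-butyldiphenylsilyloxy)-7-hydroxy-6-methyl-3-methylidene-2-oxooctahydro-2H-cyclohepta[b]furan-8-yl (2S)-2-methylbutanoate, via mixed anhydride 23 (not isolated)
Conditions: 22, 2,4,6-Cl3C6H2COCl, Et3N, toluene, rt; then 21, DMAP, rt→40 °C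
Reagents that add atoms: 2,4,6-trichlorobenzoyl chloride O=C(Cl)c1c(Cl)cc(Cl)cc1Cl (aroyl group stays only in 23)
Why: Yamaguchi esterification acylates only the secondary C8–OH because the tertiary C7–OH is inert, and the acid stereocentre comes from the chiral pool and is not enolised under these conditions.

**Step 13**
Reactants: 24 (3aS,5R,6S,7S,8S,8aR)-7-[(E)-but-2-enoyl]-5-(tert-butyldiphenylsilyloxy)-7-hydroxy-6-methyl-3-methylidene-2-oxooctahydro-2H-cyclohepta[b]furan-8-yl (2S)-2-methylbutanoate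
Product: 25 (3aS,5R,6S,7S,8S,8aR)-7-[(E)-but-2-enoyl]-5,7-dihydroxy-6-methyl-3-methylidene-2-oxooctahydro-2H-cyclohepta[b]furan-8-yl (2S)-2-methylbutanoate
Conditions: HF·pyridine, THF, 0 °C→rt
Reagents that add atoms: none
Why: Fluoride-mediated desilylation under acidic, non-nucleophilic conditions spares the ester, the enone and the α-methylene lactone and changes no stereocentre.

**Compound list**
1 | 2-methylcyclohex-2-en-1-one | CC1=CCCCC1=O | starting material
2 | (2S,3R)-2-methyl-3-(4,4,5,5-tetramethyl-1,3,2-dioxaborolan-2-yl)cyclohexan-1-one | C1CC[C@@H](B2OC(C)(C)C(C)(C)O2)[C@H](C)C1=O | intermediate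
3 | (2S,3R)-3-hydroxy-2-methylcyclohexan-1-one | C1CC[C@@H](O)[C@H](C)C1=O | intermediate
4 | (2S,3R)-3-(tert-butyldiphenylsilyloxy)-2-methylcyclohexan-1-one | C1CC[C@@H](O[Si](c2ccccc2)(c2ccccc2)C(C)(C)C)[C@H](C)C1=O | intermediate
5 | (5R,6S)-5-(tert-butyldiphenylsilyloxy)-6-methylcyclohex-2-en-1-one | C1=CC[C@@H](O[Si](c2ccccc2)(c2ccccc2)C(C)(C)C)[C@H](C)C1=O | intermediate
6 | tert-butyl acetate | CC(=O)OC(C)(C)C | starting material
7 | 1-tert-butoxy-1-(tert-butyldimethylsilyloxy)ethene | C=C(OC(C)(C)C)O[Si](C)(C)C(C)(C)C | intermediate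
8 | tert-butyl 2-[(1S,4S,5R)-3-(tert-butyldimethylsilyloxy)-5-(tert-butyldiphenylsilyloxy)-4-methylcyclohex-2-en-1-yl]acetate | CC(C)(C)OC(=O)C[C@@H]1C[C@@H](O[Si](c2ccccc2)(c2ccccc2)C(C)(C)C)[C@H](C)C(O[Si](C)(C)C(C)(C)C)=C1 | intermediate
9 | tert-butyl 3-(dimethylamino)-2-[(1R,4S,5R)-3-(tert-butyldimethylsilyloxy)-5-(tert-butyldiphenylsilyloxy)-4-methylcyclohex-2-en-1-yl]propanoate (C2 epimers) | CC(C)(C)OC(=O)C(CN(C)C)[C@@H]1C[C@@H](O[Si](c2ccccc2)(c2ccccc2)C(C)(C)C)[C@H](C)C(O[Si](C)(C)C(C)(C)C)=C1 | intermediate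
10 | N-methyl ammonium iodide of 9 (trimethylammonium salt, C2 epimers) | CC(C)(C)OC(=O)C(C[N+](C)(C)C)[C@@H]1C[C@@H](O[Si](c2ccccc2)(c2ccccc2)C(C)(C)C)[C@H](C)C(O[Si](C)(C)C(C)(C)C)=C1.[I-] | intermediate
11 | tert-butyl 2-[(1R,4S,5R)-3-(tert-butyldimethylsilyloxy)-5-(tert-butyldiphenylsilyloxy)-4-methylcyclohex-2-en-1-yl]prop-2-enoate | CC(C)(C)OC(=O)C(=C)[C@@H]1C[C@@H](O[Si](c2ccccc2)(c2ccccc2)C(C)(C)C)[C@H](C)C(O[Si](C)(C)C(C)(C)C)=C1 | intermediate
12 | tert-butyl 2-[(1S,2S,4S,5R)-2-bromo-5-(tert-butyldiphenylsilyloxy)-4-methyl-3-oxocyclohexyl]prop-2-enoate | CC(C)(C)OC(=O)C(=C)[C@@H]1C[C@@H](O[Si](c2ccccc2)(c2ccccc2)C(C)(C)C)[C@H](C)C(=O)[C@H]1Br | intermediate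
13 | 2-[(1S,2S,4S,5R)-2-bromo-5-(tert-butyldiphenylsilyloxy)-4-methyl-3-oxocyclohexyl]prop-2-enoic acid | OC(=O)C(=C)[C@@H]1C[C@@H](O[Si](c2ccccc2)(c2ccccc2)C(C)(C)C)[C@H](C)C(=O)[C@H]1Br | intermediate
14 | (3aS,5R,6S,7aR)-5-(tert-butyldiphenylsilyloxy)-6-methyl-3-methylidenehexahydro-1-benzofuran-2,7-dione (cis-fused) | C=C1C(=O)O[C@@H]2[C@H]1C[C@@H](O[Si](c3ccccc3)(c3ccccc3)C(C)(C)C)[C@H](C)C2=O | intermediate
15 | (E)-pent-3-en-2-one | C/C=C/C(C)=O | starting material
16 | (E)-1,1,1-trifluorohept-5-ene-2,4-dione | C/C=C/C(=O)CC(=O)C(F)(F)F | intermediate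
17 | (E)-1-diazopent-3-en-2-one | C/C=C/C(=O)C=[N+]=[N-] | intermediate
18 | (3aS,5R,6S,7R,7aR)-5-(tert-butyldiphenylsilyloxy)-7-[(3E)-1-diazo-2-oxopent-3-en-1-yl]-7-hydroxy-6-methyl-3-methylidenehexahydro-1-benzofuran-2(3H)-one | C=C1C(=O)O[C@@H]2[C@H]1C[C@@H](O[Si](c3ccccc3)(c3ccccc3)C(C)(C)C)[C@H](C)[C@@]2(O)C(=[N+]=[N-])C(=O)/C=C/C | intermediate
19 | (E)-1-[(3aS,5R,6S,7S,7aR)-5-(tert-butyldiphenylsilyloxy)-7-hydroxy-6-methyl-3-methylidene-2-oxooctahydro-1-benzofuran-7-yl]pent-3-ene-1,2-dione | C=C1C(=O)O[C@@H]2[C@H]1C[C@@H](O[Si](c3ccccc3)(c3ccccc3)C(C)(C)C)[C@H](C)[C@@]2(O)C(=O)C(=O)/C=C/C | intermediate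
20 | (3aS,5R,6S,7R,8aR)-7-[(E)-but-2-enoyl]-5-(tert-butyldiphenylsilyloxy)-7-hydroxy-6-methyl-3-methylidenehexahydro-2H-cyclohepta[b]furan-2,8(3H)-dione | C=C1C(=O)O[C@@H]2[C@H]1C[C@@H](O[Si](c3ccccc3)(c3ccccc3)C(C)(C)C)[C@H](C)[C@@](O)(C(=O)/C=C/C)C2=O | intermediate
21 | (3aS,5R,6S,7S,8S,8aR)-7-[(E)-but-2-enoyl]-5-(tert-butyldiphenylsilyloxy)-7,8-dihydroxy-6-methyl-3-methylideneoctahydro-2H-cyclohepta[b]furan-2-one | C=C1C(=O)O[C@@H]2[C@H]1C[C@@H](O[Si](c3ccccc3)(c3ccccc3)C(C)(C)C)[C@H](C)[C@@](O)(C(=O)/C=C/C)[C@H]2O | intermediate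
22 | (S)-2-methylbutanoic acid | CC[C@H](C)C(=O)O | starting material
23 | (2S)-2-methylbutanoic 2,4,6-trichlorobenzoic anhydride | CC[C@H](C)C(=O)OC(=O)c1c(Cl)cc(Cl)cc1Cl | intermediate
24 | (3aS,5R,6S,7S,8S,8aR)-7-[(E)-but-2-enoyl]-5-(tert-butyldiphenylsilyloxy)-7-hydroxy-6-methyl-3-methylidene-2-oxooctahydro-2H-cyclohepta[b]furan-8-yl (2S)-2-methylbutanoate | C=C1C(=O)O[C@@H]2[C@H]1C[C@@H](O[Si](c3ccccc3)(c3ccccc3)C(C)(C)C)[C@H](C)[C@@](O)(C(=O)/C=C/C)[C@H]2OC(=O)[C@@H](C)CC | intermediate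
25 | (3aS,5R,6S,7S,8S,8aR)-7-[(E)-but-2-enoyl]-5,7-dihydroxy-6-methyl-3-methylidene-2-oxooctahydro-2H-cyclohepta[b]furan-8-yl (2S)-2-methylbutanoate (CNP0331957.1) | C=C1C(=O)O[C@@H]2[C@H]1C[C@@H](O)[C@H](C)[C@@](O)(C(=O)/C=C/C)[C@H]2OC(=O)[C@@H](C)CC | target

Total step count: 13. Longest linear sequence: 11 (steps 1–3, 5–7, 9–13).

**Steps most likely to fail**

Step 10 (the new step). The equilibrium may not favour the seven-membered ring, C7a may migrate in competition, or the product may undergo a further 1,2-acyl shift or oxa-Michael closure under Cu(II).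

The fallback uses known chemistry and sets out from 18. Rh2(OAc)4 (1 mol %, CH2Cl2, rt) triggers the established carbenoid 1,2-alkyl-shift ring expansion of an α-diazo-β-hydroxy ketone. This gives the ring-expanded β-diketone (3aS,5R,6R,8aR)-7-[(E)-but-2-enoyl]-5-(tert-butyldiphenylsilyloxy)-6-methyl-3-methylidenehexahydro-2H-cyclohepta[b]furan-2,8(3H)-dione F1. Its enol is then α-hydroxylated with a Davis oxaziridine (or DMDO with Ni(acac)2), which comes back to the route at 20. In this variant C7 is set by reagent approach rather than by chirality transfer, so the C7 epimers may have to be separated.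

Step 9. The lithiated diazoketone may add to the exocyclic methylene lactone in a conjugate sense, or the basic medium may degrade 14.

The fallback sets out from 14. Dimethylamine (THF, 0 °C) masks the Michael acceptor as the Mannich base (3aS,5R,6S,7aR)-5-(tert-butyldiphenylsilyloxy)-3-[(dimethylamino)methyl]-6-methylhexahydro-1-benzofuran-2,7-dione F2. Lithiated 17 then has only the ketone to attack and gives the diazo carbinol (3aS,5R,6S,7R,7aR)-5-(tert-butyldiphenylsilyloxy)-7-[(3E)-1-diazo-2-oxopent-3-en-1-yl]-3-[(dimethylamino)methyl]-7-hydroxy-6-methylhexahydro-1-benzofuran-2(3H)-one F3. Treatment with 2.1 equiv of DMDO oxidises both the diazo carbon and the amine to the amine N-oxide diketone (3aS,5R,6S,7S,7aR) F4. At rt F4 undergoes Cope elimination, restores the methylene group and comes back to the route at 19.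

Step 11. The side-chain enone carbonyl shares the same directing hydroxyl and may be reduced as well, or hydride may arrive from the wrong face.

The fallback sets out from 20. Both ketones are deliberately reduced under Luche conditions (NaBH4, CeCl3·7H2O, MeOH, −78 °C) to the triol (3aS,5R,6S,7R,8S,8aR)-5-(tert-butyldiphenylsilyloxy)-7,8-dihydroxy-7-[(E)-1-hydroxybut-2-enyl]-6-methyl-3-methylideneoctahydro-2H-cyclohepta[b]furan-2-one F5. MnO2 (CH2Cl2, rt) then re-oxidises only the allylic alcohol, which comes back to the route at 21.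

**Further compounds**
F1 | step 10 | (3aS,5R,6R,8aR)-7-[(E)-but-2-enoyl]-5-(tert-butyldiphenylsilyloxy)-6-methyl-3-methylidenehexahydro-2H-cyclohepta[b]furan-2,8(3H)-dione (C7 epimers/enol) | C=C1C(=O)O[C@@H]2[C@H]1C[C@@H](O[Si](c3ccccc3)(c3ccccc3)C(C)(C)C)[C@H](C)C(C(=O)/C=C/C)C2=O
F2 | step 9 | (3aS,5R,6S,7aR)-5-(tert-butyldiphenylsilyloxy)-3-[(dimethylamino)methyl]-6-methylhexahydro-1-benzofuran-2,7-dione (C3 epimers) | CN(C)CC1C(=O)O[C@@H]2[C@H]1C[C@@H](O[Si](c3ccccc3)(c3ccccc3)C(C)(C)C)[C@H](C)C2=O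
F3 | step 9 | (3aS,5R,6S,7R,7aR)-5-(tert-butyldiphenylsilyloxy)-7-[(3E)-1-diazo-2-oxopent-3-en-1-yl]-3-[(dimethylamino)methyl]-7-hydroxy-6-methylhexahydro-1-benzofuran-2(3H)-one | CN(C)CC1C(=O)O[C@@H]2[C@H]1C[C@@H](O[Si](c3ccccc3)(c3ccccc3)C(C)(C)C)[C@H](C)[C@@]2(O)C(=[N+]=[N-])C(=O)/C=C/C
F4 | step 9 | N-oxide of the (3aS,5R,6S,7S,7aR)-3-[(dimethylamino)methyl] analogue of diketone 19 | C[N+](C)([O-])CC1C(=O)O[C@@H]2[C@H]1C[C@@H](O[Si](c3ccccc3)(c3ccccc3)C(C)(C)C)[C@H](C)[C@@]2(O)C(=O)C(=O)/C=C/C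
F5 | step 11 | (3aS,5R,6S,7R,8S,8aR)-5-(tert-butyldiphenylsilyloxy)-7,8-dihydroxy-7-[(E)-1-hydroxybut-2-enyl]-6-methyl-3-methylideneoctahydro-2H-cyclohepta[b]furan-2-one (carbinol epimers) | C=C1C(=O)O[C@@H]2[C@H]1C[C@@H](O[Si](c3ccccc3)(c3ccccc3)C(C)(C)C)[C@H](C)[C@@](O)(C(O)/C=C/C)[C@H]2O
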